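# Proposed synthesis of (3R)-8-hydroxy-6-methoxy-3-(6-oxoundecyl)-3,4-dihydroisocoumarin (17) by conjunctive coupling at C3/C4

## The problem

The target 17 is a benzo-fused δ-lactone. Ring A is a benzene ring with a free phenol at C8 and a methyl ether at C6; ring B (C1, O2, C3, C4, C4a, C8a) is the lactone; C3 carries an eleven-carbon chain (C1′–C11′) with a ketone at C6′. The only stereocentre is C3 (R). It is insulated from every other functional group, so nothing in the molecule can relay chirality to it and it has to be set by a catalyst, a reagent or a chiral building block. Ring A is a phloroglucinol carboxylate whose three oxygen-bearing positions must end up different: OMe at C6, free OH at C8, and carbon (the C4a–C4 bond) at the third. The lactone opens under base and nucleophiles, the chain ketone cannot meet an organometallic reagent unmasked, and the acidic, chelating C8 phenol must be covered whenever a carbanion or a boron ate complex is present. The C3–C4 unit invites a three-component assembly, because C3 bears oxygen and the chain carbon C1′ while C4 is bound to the arene carbon C4a. That is the pattern of a vinylboron unit that has received an alkyl group at its boron-bearing carbon and an aryl group at its terminal carbon, with boron standing in for the later oxygen. The carboxyl carbon C1 on C8a, ortho to C4a, then captures that oxygen to close ring B.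

## Retrosynthesis

**17 to 16.** The lactone bond C1–O2 is opened to the methyl ester and the free C3 alcohol, the C8 phenol is covered as its methoxymethyl ether and the C6′ ketone as its dioxolane, which gives hydroxy ester 16. Carrying a closed lactone and a free phenol through organometallic steps was rejected, since neither survives an ate complex or alkaline peroxide. All three changes are reversed by aqueous acid, so a single forward operation should deliver 17; it must cleave two acetals and drive a six-membered transesterification without touching C3.

**16 to 15.** The C3–O bond is traced back to a C3–B bond in pinacol boronate 15. Boron is a masked hydroxyl that tolerates the coupling conditions and is converted with retention, so the configuration of 15 is that of 16. The forward oxidation must leave the hindered methyl ester and both acetals alone.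

**15 to 4, 12 and 13.** Both bonds flanking the C3–C4 unit, C4–C4a and C3–C1′, are cut at once. This gives aryl triflate 4, vinylboronic pinacol ester 12 and the chain alkyllithium 13, the last two combined as ate complex 14. The neighbouring single cuts are weaker:
- C4–C4a alone needs an aryl nucleophile next to an ester to open a chiral epoxide.
- C3–C1′ alone needs an enantioselective addition to an easily enolised arylacetaldehyde.
- C3–C4 alone, through a lateral benzylic anion and an aldehyde, gives no control at C3.

The double cut divides the molecule into three pieces of comparable size and lets the catalyst create C3 in the same step. The forward reaction needs complete consumption of 13 before 4 enters, removal of halide, and the correct ligand enantiomer.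

**4 to 1.** Only C–O bonds change. Triflate 4 comes from phenol 3 by methoxymethylation, 3 from the symmetric diol 2 by triflation of one of two equivalent hydroxyls, and 2 from methyl 2,4,6-trihydroxybenzoate 1 by methylation of the one hydroxyl not hydrogen-bonded to the ester. The order uses the acidity difference first; after the first triflation the ring is deactivated and the remaining hydroxyl is chelated, which should hold the reaction at the monotriflate.

**13 to 5 and 7.** The alkyllithium 13 comes from iodide 11 by lithium–iodine exchange, 11 from alcohol 10, and 10 from hydroxy ketone 9 by ketalisation. Ketone 9 is cut at C6′–C7′ into Weinreb amide 6 and pentylmagnesium bromide 8 (from 1-bromopentane 7). Amide 6 is ring-opened ε-caprolactone 5, which supplies C1′–C6′ with its two ends already differentiated. The amide is preferred to direct addition to the lactone because it stops cleanly at the ketone.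

## Roads not taken

**Alternative 1:** Ring A is cut at C4a–C8a and built last. An open-chain diketo-dioxinone A1 would undergo amine-induced aldol addition of the dioxinone α-carbon to the ketone that becomes C4a, then dehydration and enolisation, to give benzodioxinone A2.
- Merits: the oxygens of ring A arise already differentiated. The C6 oxygen is a free phenol ready for methylation, and the C8 oxygen and C1 are tied together in the dioxinone, which later acylates the C3 oxygen to close ring B. No triflate and no precious metal are needed.
- Weak points: the key step does not create C3, so a separate asymmetric reaction on the chain is needed before A1. A1 is a sensitive tricarbonyl compound that takes several acylation steps to assemble. Its C3 silyloxy group lies β to the C4a ketone, so the amine base can trigger elimination in competition with the aldol closure. Methylation, desilylation with lactonisation and ketal hydrolysis still follow A2.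
- Comparison: on oxygen differentiation this road is better than the chosen plan, which depends on a regioselective methylation (step 1) and a monotriflation of a symmetric diol (step 2). The chosen plan offsets this by making both C–C bonds and the stereocentre in one catalytic step from three simple pieces, with a shorter sequence overall.

**Alternative 2:** The ring oxygen O2 is excised, so that C1–O2 and O2–C3 trace back to the C1–C3 bond of the racemic indanone A3. A Baeyer–Villiger monooxygenase would oxidise one enantiomer of A3 with migration of the alkyl-bearing carbon while the other enantiomer racemises through its enol, giving lactone A4.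
- Merits: A3 should be available by alkylating a dimethoxyindanone with an iodide such as 11. A dynamic kinetic resolution can in principle convert all the material, and no carboxyl protecting group or transition metal is needed.
- Weak points: the enzyme must accept a long lipophilic 2-substituent carrying a ketal, whereas this transformation is established for small alkyl groups. It must also migrate the alkyl carbon rather than the electron-rich aryl carbon, which is the intrinsically better migrating group. Racemisation of A3 must outpace oxidation of the slow enantiomer. A4 then needs chelation-directed removal of the C8 methyl group and ketal hydrolysis.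
- Comparison: if a suitable enzyme exists, this road is shorter than the chosen plan. The chosen plan instead uses a small-molecule catalyst whose scope covers primary alkyl migrating groups and aryl triflates, with both ligand enantiomers available and no enzyme screening.

**Alternative 3:** Four bonds of ring A are cut (C4a–C5, C5–C6, C7–C8, C8–C8a) and ring B is made first as the chiral diazoacetyl dihydropyranone A5. Irradiation of A5 with methoxyethyne A6 would give lactone ketal A7 by Wolff rearrangement to a vinylketene, [2+2] addition, four-electron ring opening and six-electron closure.
- Merits: the mechanism places the C8 hydroxyl and the C6 methoxy group regiospecifically, with no protecting group on ring A. A7 is one ketal hydrolysis away from 17, a shorter endgame than the chosen plan.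
- Weak points: C3 must be set earlier by a separate enantioselective synthesis of the dihydropyranone. A5 needs several steps and is base-sensitive, since its dienolate can expel the ring oxygen. A6 is volatile and unstable and must be used in excess. The photochemical cascade passes through a ketene conjugated to the lactone, where side reactions are hard to foresee.
- Comparison: the chosen plan starts from a cheap preformed arene, sets C3 in the bond-forming step, uses thermally robust intermediates and needs fewer steps in total.

Key step: step 8

Assumption: (Rp,Rp)-MandyPhos here means (Rp,Rp)-1,1′-bis[bis(4-methoxy-3,5-dimethylphenyl)phosphino]-2,2′-bis[(S)-α-(dimethylamino)benzyl]ferrocene, and this enantiomer is taken to give the (R)-boronate with a primary alkyl migrating group; the sense would be confirmed on a model pair, and the antipodal ligand would be used if it proves opposite, with nothing else changed.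

## Route

Step 1
Reactants: 1 methyl 2,4,6-trihydroxybenzoate
Product: 2 methyl 2,6-dihydroxy-4-methoxybenzoate
Conditions: MeOH (1.1 equiv), PPh3, DIAD, THF, 0 °C → rt
Reagents that add atoms: methanol, CO
Why: Mitsunobu etherification; the C4 hydroxyl is the most acidic and the only one not hydrogen-bonded to the ester, and chelated ortho-phenols are poor Mitsunobu partners, so methylation should stop at the 4-ether.

Step 2
Reactants: 2 methyl 2,6-dihydroxy-4-methoxybenzoate
Product: 3 methyl 2-hydroxy-4-methoxy-6-(trifluoromethylsulfonyloxy)benzoate
Conditions: Tf2O (1.05 equiv), pyridine, CH2Cl2, −20 → 0 °C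
Reagents that add atoms: trifluoromethanesulfonic anhydride, O=S(=O)(OS(=O)(=O)C(F)(F)F)C(F)(F)F
Why: O-Sulfonylation of a phenol; the two hydroxyls are equivalent, and after the first triflation the ring is electron-poorer and the remaining hydroxyl is tightly chelated to the ester, which should hold the reaction at the monotriflate.

Step 3
Reactants: 3 methyl 2-hydroxy-4-methoxy-6-(trifluoromethylsulfonyloxy)benzoate
Product: 4 methyl 4-methoxy-2-(methoxymethoxy)-6-(trifluoromethylsulfonyloxy)benzoate
Conditions: MOMCl, iPr2NEt, CH2Cl2, 0 → 40 °C
Reagents that add atoms: chloromethyl methyl ether, COCCl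
Why: Methoxymethylation of a phenol with a reactive α-chloro ether and a hindered amine base; the aryl triflate is stable to these non-nucleophilic conditions.

Step 4
Reactants: 5 ε-caprolactone
Product: 6 6-hydroxy-N-methoxy-N-methylhexanamide
Conditions: MeNHOMe·HCl, AlMe3, CH2Cl2, 0 °C → rt; aqueous work-up
Reagents that add atoms: N,O-dimethylhydroxylamine hydrochloride, CNOC.Cl
Why: Weinreb aminolysis of a lactone by the aluminium amide formed from AlMe3 and the amine salt; ring opening releases the primary alcohol and gives the Weinreb amide.

Step 5
Reactants: 6 6-hydroxy-N-methoxy-N-methylhexanamide; 7 1-bromopentane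
Product: 9 1-hydroxyundecan-6-one, via pentylmagnesium bromide 8 (not isolated)
Conditions: 7, Mg, THF, rt; then 6 (8 in 2.5-fold amount), THF, 0 °C → rt; aq. NH4Cl
Reagents that add atoms: none
Why: Grignard addition to a Weinreb amide; one equivalent of 8 is spent on the hydroxyl, and the chelated tetrahedral intermediate prevents a second addition, so the ketone appears only on work-up.

Step 6
Reactants: 9 1-hydroxyundecan-6-one
Product: 10 5-(2-pentyl-1,3-dioxolan-2-yl)pentan-1-ol
Conditions: HOCH2CH2OH (5 equiv), p-TsOH·H2O (cat.), benzene, reflux, Dean–Stark
Reagents that add atoms: ethane-1,2-diol, OCCO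
Why: Acid-catalysed ketalisation with azeotropic removal of water; the five-membered dioxolane is favoured over mixed open-chain ketals with the remote primary alcohol.

Step 7
Reactants: 10 5-(2-pentyl-1,3-dioxolan-2-yl)pentan-1-ol
Product: 11 2-(5-iodopentyl)-2-pentyl-1,3-dioxolane
Conditions: I2, PPh3, imidazole, CH2Cl2, 0 °C → rt
Reagents that add atoms: iodine, II
Why: Appel-type iodination of a primary alcohol through its alkoxyphosphonium salt; imidazole buffers the acid released and so protects the dioxolane.

Step 8
Reactants: 11 2-(5-iodopentyl)-2-pentyl-1,3-dioxolane; 12 vinylboronic acid pinacol ester (4,4,5,5-tetramethyl-2-vinyl-1,3,2-dioxaborolane); 4 methyl 4-methoxy-2-(methoxymethoxy)-6-(trifluoromethylsulfonyloxy)benzoate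
Product: 15 methyl 4-methoxy-2-(methoxymethoxy)-6-[(2R)-7-(2-pentyl-1,3-dioxolan-2-yl)-2-(4,4,5,5-tetramethyl-1,3,2-dioxaborolan-2-yl)heptyl]benzoate, via [5-(2-pentyl-1,3-dioxolan-2-yl)pentyl]lithium 13 (not isolated), via lithium alkyl(vinyl)pinacolboronate complex 14 (not isolated)
Conditions: 11, tert-butyllithium (2.0 equiv), Et2O/pentane, −78 °C; 12 (1.05 equiv), −78 °C → rt; solvent exchange to THF, KOTf; then 4, Pd(OAc)2 (2 mol %), (Rp,Rp)-MandyPhos (2.4 mol %), THF, 60 °C
Reagents that add atoms: none
Why: Enantioselective palladium-catalysed conjunctive cross-coupling of an alkyl(vinyl)boron ate complex with an aryl triflate, a known reaction type for primary alkyl migrating groups. Lithium–iodine exchange on 11 gives 13, which adds to the boron of 12 to form the four-coordinate boronate 14; the slight excess of 12 ensures that no free alkyllithium remains to attack the ester or the triflate of 4. Zerovalent palladium inserts into the C–OTf bond of 4 to give a cationic divalent arylpalladium complex whose vacant site binds the vinyl group of 14. The chain carbon C1′ then migrates from boron to the boron-bearing carbon (C3) anti to palladium while palladium bonds the terminal carbon (C4), and reductive elimination from the resulting β-boryl alkyl(aryl)palladium joins C4 to C4a faster than β-hydride elimination because of the wide-bite-angle bisphosphine. No ring is closed. The C3 stereocentre is set in the metallate shift by the face of the bound vinyl group that the chiral MandyPhos ligand leaves open, so the ligand enantiomer alone decides (R) against (S). The step needs conjunctive coupling to win over direct transfer of vinyl or alkyl to palladium, which is secured by the non-coordinating triflate leaving group, the pinacol ligand on boron and the removal of iodide as KI by KOTf, while the regiochemistry (aryl to the terminal carbon, alkyl to the boron-bearing carbon) is intrinsic to the mechanism. The ester, the methoxymethyl ether and the dioxolane are inert to the ate complex.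

Step 9
Reactants: 15 methyl 4-methoxy-2-(methoxymethoxy)-6-[(2R)-7-(2-pentyl-1,3-dioxolan-2-yl)-2-(4,4,5,5-tetramethyl-1,3,2-dioxaborolan-2-yl)heptyl]benzoate
Product: 16 methyl 2-[(2R)-2-hydroxy-7-(2-pentyl-1,3-dioxolan-2-yl)heptyl]-4-methoxy-6-(methoxymethoxy)benzoate
Conditions: 30% H2O2, 3 M NaOH, THF, 0 °C → rt
Reagents that add atoms: hydrogen peroxide, OO
Why: Oxidation of a secondary alkylboronic ester with alkaline hydrogen peroxide; the 1,2-shift of C3 from boron to oxygen proceeds with retention, so (R) is carried over. The doubly ortho-substituted methyl ester resists saponification at this temperature, and any ring closure that begins here is completed in step 10.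

Step 10
Reactants: 16 methyl 2-[(2R)-2-hydroxy-7-(2-pentyl-1,3-dioxolan-2-yl)heptyl]-4-methoxy-6-(methoxymethoxy)benzoate
Product: 17 (3R)-8-hydroxy-6-methoxy-3-(6-oxoundecyl)-3,4-dihydro-1H-isochromen-1-one
Conditions: 3 M HCl, THF, 50 °C
Reagents that add atoms: water, O
Why: Acid-catalysed acetal hydrolysis and lactonisation; the methoxymethyl ether and the dioxolane are cleaved, and the C3 hydroxyl displaces methanol from the ortho ester in a six-membered transesterification that is favoured by the hydrogen bond from the freed C8 phenol to the lactone carbonyl. C3 is not involved in any bond breaking, so its configuration is kept.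

## Compound list

1 | methyl 2,4,6-trihydroxybenzoate | COC(=O)c1c(O)cc(O)cc1O | starting material
2 | methyl 2,6-dihydroxy-4-methoxybenzoate | COC(=O)c1c(O)cc(OC)cc1O | intermediate
3 | methyl 2-hydroxy-4-methoxy-6-(trifluoromethylsulfonyloxy)benzoate | COC(=O)c1c(O)cc(OC)cc1OS(=O)(=O)C(F)(F)F | intermediate
4 | methyl 4-methoxy-2-(methoxymethoxy)-6-(trifluoromethylsulfonyloxy)benzoate | COCOc1cc(OC)cc(OS(=O)(=O)C(F)(F)F)c1C(=O)OC | intermediate
5 | ε-caprolactone (oxepan-2-one) | O=C1CCCCCO1 | starting material
6 | 6-hydroxy-N-methoxy-N-methylhexanamide | CON(C)C(=O)CCCCCO | intermediate
7 | 1-bromopentane | CCCCCBr | starting material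
8 | pentylmagnesium bromide | CCCCC[Mg]Br | intermediate
9 | 1-hydroxyundecan-6-one | CCCCCC(=O)CCCCCO | intermediate
10 | 5-(2-pentyl-1,3-dioxolan-2-yl)pentan-1-ol | CCCCCC1(CCCCCO)OCCO1 | intermediate
11 | 2-(5-iodopentyl)-2-pentyl-1,3-dioxolane | CCCCCC1(CCCCCI)OCCO1 | intermediate
12 | vinylboronic acid pinacol ester (4,4,5,5-tetramethyl-2-vinyl-1,3,2-dioxaborolane) | C=CB1OC(C)(C)C(C)(C)O1 | starting material
13 | [5-(2-pentyl-1,3-dioxolan-2-yl)pentyl]lithium | [Li]CCCCCC1(CCCCC)OCCO1 | intermediate
14 | lithium 4,4,5,5-tetramethyl-2-[5-(2-pentyl-1,3-dioxolan-2-yl)pentyl]-2-vinyl-1,3,2-dioxaborolan-2-uide | [Li+].C=C[B-]1(CCCCCC2(CCCCC)OCCO2)OC(C)(C)C(C)(C)O1 | intermediate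
15 | methyl 4-methoxy-2-(methoxymethoxy)-6-[(2R)-7-(2-pentyl-1,3-dioxolan-2-yl)-2-(4,4,5,5-tetramethyl-1,3,2-dioxaborolan-2-yl)heptyl]benzoate | CCCCCC1(CCCCC[C@@H](B2OC(C)(C)C(C)(C)O2)Cc2cc(OC)cc(OCOC)c2C(=O)OC)OCCO1 | intermediate
16 | methyl 2-[(2R)-2-hydroxy-7-(2-pentyl-1,3-dioxolan-2-yl)heptyl]-4-methoxy-6-(methoxymethoxy)benzoate | CCCCCC1(CCCCC[C@@H](O)Cc2cc(OC)cc(OCOC)c2C(=O)OC)OCCO1 | intermediate
17 | (3R)-8-hydroxy-6-methoxy-3-(6-oxoundecyl)-3,4-dihydro-1H-isochromen-1-one | CCCCCC(=O)CCCCC[C@@H]1Cc2cc(OC)cc(O)c2C(=O)O1 | target

## Step count and risks

Total: 10 steps. Longest linear sequence: 7 steps (5 to 17 through steps 4–10); the arene branch (steps 1–3) joins at step 8.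

**Step 8 (key step).** Three things are most likely to go wrong:
- Iodide left from the lithium–iodine exchange can occupy the cationic palladium centre, which shuts down alkene binding and diverts the ate complex into direct vinyl or alkyl transfer.
- The ortho ester carbonyl of the arylpalladium can compete with the vinyl group for the vacant site, slowing the metallate shift.
- The ortho substituent can erode enantioselectivity.

The fallback changes how the ate complex is assembled, so that no halide is present. It sets out from 11, which is borylated with bis(pinacolato)diboron under copper iodide (CuI) catalysis with PPh3 and LiOMe in DMF to give 4,4,5,5-tetramethyl-2-[5-(2-pentyl-1,3-dioxolan-2-yl)pentyl]-1,3,2-dioxaborolane F1, which is purified free of salts. Halide-free vinyllithium, made from tetravinylstannane and n-butyllithium, is then added to F1 in Et2O/THF. This comes back to the route at 14, which is coupled with 4 under the palladium conditions of step 8, without KOTf, to give 15.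

**Step 2.** Loss of mono-selectivity: the second, equivalent hydroxyl may also be triflated if chelation and ring deactivation do not slow it enough. The fallback reverses the order of differentiation. It sets out from 2, which is mono-protected with one equivalent of MOMCl and iPr2NEt to give methyl 2-hydroxy-4-methoxy-6-(methoxymethoxy)benzoate F2; here the remaining hydroxyl stays chelated and unreactive toward the alkylating agent. Triflation of F2 with Tf2O and pyridine comes back to the route at 4.

**Step 10.** The three acid-triggered events run at different rates, so ring closure may lag behind deprotection and leave open-chain material. Formaldehyde released from the methoxymethyl group can also be captured by the electron-rich ring A on prolonged heating. The fallback separates ring closure from deprotection. It sets out from 16, which is treated with NaH (0.2 equiv) in THF at 0 °C, so that the C3 alkoxide acylates itself on the ester and gives (3R)-6-methoxy-8-(methoxymethoxy)-3-[5-(2-pentyl-1,3-dioxolan-2-yl)pentyl]-3,4-dihydro-1H-isochromen-1-one F3. Brief treatment of F3 with dilute HCl in THF at room temperature then removes both acetals and comes back to the route at 17.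

**Step 7.** Acid set free during phosphonium activation can open the dioxolane if the buffering by imidazole is insufficient. The fallback replaces phosphonium activation by sulfonate displacement. It sets out from 10, which is converted with MsCl and Et3N in CH2Cl2 at 0 °C into 5-(2-pentyl-1,3-dioxolan-2-yl)pentyl methanesulfonate F4. Displacement with NaI in acetone at reflux comes back to the route at 11.

## Further compounds

F1 | step 8 | 4,4,5,5-tetramethyl-2-[5-(2-pentyl-1,3-dioxolan-2-yl)pentyl]-1,3,2-dioxaborolane | CCCCCC1(CCCCCB2OC(C)(C)C(C)(C)O2)OCCO1
F2 | step 2 | methyl 2-hydroxy-4-methoxy-6-(methoxymethoxy)benzoate | COCOc1cc(OC)cc(O)c1C(=O)OC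
F3 | step 10 | (3R)-6-methoxy-8-(methoxymethoxy)-3-[5-(2-pentyl-1,3-dioxolan-2-yl)pentyl]-3,4-dihydro-1H-isochromen-1-one | CCCCCC1(CCCCC[C@@H]2Cc3cc(OC)cc(OCOC)c3C(=O)O2)OCCO1
F4 | step 7 | 5-(2-pentyl-1,3-dioxolan-2-yl)pentyl methanesulfonate | CCCCCC1(CCCCCOS(C)(=O)=O)OCCO1
A1 | alternative 1 | 6-[(6R)-6-(tert-butyldimethylsilyloxy)-2,4-dioxo-11-(2-pentyl-1,3-dioxolan-2-yl)undecyl]-2,2-dimethyl-4H-1,3-dioxin-4-one | CC1(C)OC(=O)C=C(CC(=O)CC(=O)C[C@H](O[Si](C)(C)C(C)(C)C)CCCCCC2(CCCCC)OCCO2)O1
A2 | alternative 1 | 7-hydroxy-2,2-dimethyl-5-[(2R)-2-(tert-butyldimethylsilyloxy)-7-(2-pentyl-1,3-dioxolan-2-yl)heptyl]-4H-1,3-benzodioxin-4-one | CC1(C)Oc2cc(O)cc(C[C@H](O[Si](C)(C)C(C)(C)C)CCCCCC3(CCCCC)OCCO3)c2C(=O)O1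
A3 | alternative 2 | racemic 5,7-dimethoxy-2-[5-(2-pentyl-1,3-dioxolan-2-yl)pentyl]-2,3-dihydro-1H-inden-1-one | CCCCCC1(CCCCCC2Cc3cc(OC)cc(OC)c3C2=O)OCCO1
A4 | alternative 2 | (3R)-6,8-dimethoxy-3-[5-(2-pentyl-1,3-dioxolan-2-yl)pentyl]-3,4-dihydro-1H-isochromen-1-one | CCCCCC1(CCCCC[C@@H]2Cc3cc(OC)cc(OC)c3C(=O)O2)OCCO1
A5 | alternative 3 | (6R)-4-(2-diazoacetyl)-6-[5-(2-pentyl-1,3-dioxolan-2-yl)pentyl]-5,6-dihydro-2H-pyran-2-one | CCCCCC1(CCCCC[C@@H]2CC(C(=O)C=[N+]=[N-])=CC(=O)O2)OCCO1
A6 | alternative 3 | methoxyethyne | COC#C
A7 | alternative 3 | (3R)-8-hydroxy-6-methoxy-3-[5-(2-pentyl-1,3-dioxolan-2-yl)pentyl]-3,4-dihydro-1H-isochromen-1-one | CCCCCC1(CCCCC[C@@H]2Cc3cc(OC)cc(O)c3C(=O)O2)OCCO1
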